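The earlier runs and the new flask are simulated with constants of no real substance, and the scatter is random.

**The vessel.** The vessel is closed, stirred and held at one temperature, and in it free enzyme turns starting material into target.

in all of them: starting material 0.17 M; free enzyme 34 µM; temperature 25 °C
- elm: the very flask that is asked about, followed so far
- flask: time 4.0 min

elm run (percent of the starting material charged)

| time / min | target / % |
|---|---|
| 0.500 | 72.7 |
| 1.00 | 61.3 |
| 1.33 | 55.5 |
| 2.00 | 47.6 |
| 2.50 | 43.9 |
| 3.00 | 43.1 |

(readings scatter by 1 percentage point)

- teal: at 4.0 min add free enzyme, 100 % of the amount charged, then wait 4.0 min
- amber: change nothing and wait 4.0 min more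
- ochre: at 4.0 min take out 90 % of the target then present, then wait 4.0 min
- grey: at 4.0 min raise the temperature by 25 K, then wait 4.0 min

- what is taken out of target is counted as made
- additions bring no volume worth counting

* target, in percent of the starting material first charged, at 4.0 min
* the option that brings most further target ("none" if no option brings more than 2 percentage points) (teal / amber / ochre / grey / none)
* target present, with what was taken out counted in, in percent of the starting material first charged, after teal
* target present, with what was taken out counted in, in percent of the starting material first charged, after amber

**Reading the fall.** Target in the elm flask, which is this flask followed so far, falls from 72.7 % at 0.500 min to 43.1 % at 3.00 min. The last two readings differ by 0.8 percentage points, less than the scatter of 1 point. We therefore read a passage from kinetic to thermodynamic control, with something unseen sharing the charge with target. The gap to the last reading halves in about 0.552 min, which is short against the 4.0 min of waiting. Neglecting any starting material left, the last reading gives 1.32 for the missing part of the charge over target. We carry this ratio, the split.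

**Turned round.** By our reckoning, target stands at 43.1 % of the charge, and this is our value for now. Waiting leaves the split as it is, so we expect less than 2 points from amber or teal. Ochre takes out 38.8 %, and the remainder divides again by the split, which gives 65.2 % counted in, a gain of 22 points. For grey to beat that, heating would have to bring the split down to 0.534, a factor of 2.47 from where this flask stands. One temperature shows no direction for that, so we commit to ochre.

**The flask.** The forecast gave 41 %, ochre, 40 % and 40.3 %, holding that “the remaining pool refills it”. The simulation gives 42.0 % now, 41.3 % after teal and 41.1 % after amber, with gains of 21 points by ochre and 42 points by grey, so the best option is grey.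

    free enzyme → unfolded enzyme (k = 8.40 × 10⁻⁴ /s, Ea = 242 kJ/mol)
    starting material + free enzyme → target + free enzyme, rate k2*[starting material]^3*[free enzyme]/(1 + ([starting material]/Kh2)^3) (0.160 M, k = 5.80 × 10⁶ /M³/s, Ea = 10.0 kJ/mol)
    target ⇌ isomer of the product (K = 1.40, k = 0.0100 /s, Ea = 81.0 kJ/mol, ΔH = −68.0 kJ/mol)
    (constants at 25 °C)

**The split again.** Beside 2.01 % of starting material, the missing part is the isomer of the product, which in this flask at 4.00 min stands to target as 1.33. After grey, target holds 83.9 %, a split of 0.192, below 0.534. The path from target to isomer of the product, both ways, is the main reason for the low target in this flask: the run without that path holds 98.0 % target at 4.0 min instead of 42.0 %. In the neighbour flask, charged with 58.8 % of this flask's free enzyme, the split and the 2.6 % of starting material left give 42.0 %, and that flask holds 41.8 % target.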